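**Retrosynthetic overview**
- The target comes from C8-selective tigloylation of an 8,9-cis-diol, which comes from syn-dihydroxylation of a macrocyclic Z-C8=C9 alkene closed by ring-closing metathesis (ten-membered carbocycle formed last).
- The metathesis diene comes from a gold-catalysed cycloisomerization with 1,2-methyl shift of a 2-hydroxy-2-alkynyl vinyl ketone; this builds the 3(2H)-furanone and the quaternary C10 by chirality transfer from a tertiary carbinol.
- That ketone comes from Sonogashira union (C3–C4) of a Z-vinyl iodide lactone with an (S)-α-hydroxy-α-ethynyl vinyl ketone made from ethyl pyruvate.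
- The lactone fragment comes from a butenolide (asymmetric propiolate addition, semihydrogenation), then trans conjugate vinylation/α-methylenation, then a new one-step chlorohydroxylation of the α-methylene lactone.
- Ring order: γ-lactone first, furanone second, ten-membered carbocycle last.

Assumption: in steps 3 and 7 the ligand enantiomer written is taken to be the one that gives the stated configuration; if its sense of induction is opposite, the antipodal ligand is used.
Locants C1–C15 in the text follow germacrane numbering: C1 furanone C=O, C2=C3 furanone alkene, C3–O–C10 ether bridge, C4 (methyl C15)=C5, C6 lactone O–CH, C7, C8 (tiglate), C9 (OH), C10 (methyl C14), C11 (OH, C13H2Cl), C12 lactone C=O.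

**Route**

Step 1
Reactants: 1 but-2-yn-1-ol
Product: 3 (Z)-3-iodobut-2-en-1-ol, via cyclic vinylalanate 2 (not isolated)
Conditions: NaAlH2(OCH2CH2OMe)2, THF, 0 °C to rt; then I2, −78 °C
Reagents that add atoms: iodine, II
Why: hydroxyl-directed trans-hydroalumination of the propargylic alcohol places aluminium on C3 inside a five-membered alkoxyalanate, and iodinolysis with retention gives only the Z vinyl iodide (hydroalumination–iodination).

Step 2
Reactants: 3 (Z)-3-iodobut-2-en-1-ol
Product: 4 (Z)-3-iodobut-2-enal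
Conditions: MnO2, CH2Cl2, rt
Reagents that add atoms: none
Why: allylic alcohol oxidation with activated MnO2 is neutral, so the Z geometry of the β-iodo enal is kept (the aldehyde is used at once).

Step 3
Reactants: 4 (Z)-3-iodobut-2-enal; 5 methyl propiolate
Product: 6 methyl (4R,5Z)-4-hydroxy-6-iodohept-5-en-2-ynoate
Conditions: ZnMe2, (S,S)-ProPhenol (10 mol%), Ph3PO (20 mol%), toluene, 4 °C
Reagents that add atoms: none
Why: dinuclear zinc–ProPhenol catalysed asymmetric alkynylation of an enal by the zinc acetylide of methyl propiolate, with catalyst-controlled Si-face attack setting the carbinol centre that becomes C6.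

Step 4
Reactants: 6 methyl (4R,5Z)-4-hydroxy-6-iodohept-5-en-2-ynoate
Product: 8 (5S)-5-[(Z)-2-iodoprop-1-en-1-yl]furan-2(5H)-one, via Z-hydroxy dienoate 7 (not isolated)
Conditions: H2 (1 atm), Pd/CaCO3 poisoned with Pb(OAc)2, quinoline, EtOAc, rt
Reagents that add atoms: none
Why: Lindlar-type cis-semihydrogenation of the conjugated ynoate (faster than reduction of the trisubstituted vinyl iodide over the poisoned catalyst) gives the Z-γ-hydroxy enoate, which lactonizes spontaneously to the butenolide without touching the stereocentre.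

Step 5
Reactants: 8 (5S)-5-[(Z)-2-iodoprop-1-en-1-yl]furan-2(5H)-one; 9 vinylmagnesium bromide
Product: 12 (4S,5S)-5-[(Z)-2-iodoprop-1-en-1-yl]-3-methylene-4-vinyldihydrofuran-2(3H)-one, via Mannich base 10 (not isolated), via ammonium iodide 11 (not isolated)
Conditions: CuBr·SMe2 (10 mol%), THF, −78 °C; then CH2=NMe2+ I−, −78 °C to rt; then MeI; then aq. NaHCO3
Reagents that add atoms: dimethylmethyleneiminium iodide, C=[N+](C)C.[I-]
Why: copper-catalysed conjugate addition of the vinyl Grignard reagent anti to the C5 substituent sets the trans C6/C7 relationship (4S), the magnesium enolate is trapped by the iminium salt (Mannich reaction), and N-methylation/Hofmann-type elimination gives the α-methylene lactone.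

Step 6
Reactants: 12 (4S,5S)-5-[(Z)-2-iodoprop-1-en-1-yl]-3-methylene-4-vinyldihydrofuran-2(3H)-one
Product: 14 (3S,4R,5S)-3-(chloromethyl)-3-hydroxy-5-[(Z)-2-iodoprop-1-en-1-yl]-4-vinyldihydrofuran-2(3H)-one, via chlorotitanium enolate 13 (not isolated)
Conditions: TiCl4 (1.2 equiv), CH2Cl2, −78 °C; then 2-(phenylsulfonyl)-3-phenyloxaziridine, −78 to −40 °C; aq. NH4Cl
Reagents that add atoms: titanium tetrachloride, Cl[Ti](Cl)(Cl)Cl; 2-(phenylsulfonyl)-3-phenyloxaziridine, O=S(=O)(c1ccccc1)N1OC1c1ccccc1
Why: Proposed new method: TiCl4 activates the lactone carbonyl and delivers chloride to the exocyclic CH2 (C13) by conjugate addition, giving reversibly a β-chloro titanium enolate as in the TiCl4-mediated halo-aldol reaction, and this enolate is intercepted by an electrophilic oxygen donor instead of an aldehyde, the oxaziridine approaching C11 anti to the C7 vinyl group so that the new tertiary hydroxyl is cis to H7 (11S) and only the electron-poor alkene reacts; the closest known reactions are the halo-aldol reaction of enones/enoates and the sulfonyloxaziridine α-hydroxylation of enolates.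

Step 7
Reactants: 15 ethyl pyruvate; 16 ethynyltrimethylsilane
Product: 18 ethyl (S)-2-hydroxy-2-methylbut-3-ynoate, via silylalkyne ester 17 (not isolated)
Conditions: (S,S)-iPr-Phebox–Rh(OAc)2(H2O) (3 mol%), Et2O, 25 °C; then K2CO3 (cat.), EtOH, rt
Reagents that add atoms: none
Why: Rh–Phebox-catalysed direct asymmetric alkynylation of the α-keto ester (base-free, so the pyruvate does not self-condense) sets the (S) tertiary carbinol that becomes C1 and is later relayed to C10, and carbonate-catalysed ethanolysis removes the silyl group in the same flask.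

Step 8
Reactants: 18 ethyl (S)-2-hydroxy-2-methylbut-3-ynoate; 9 vinylmagnesium bromide
Product: 20 (S)-4-hydroxy-4-methylhex-1-en-5-yn-3-one, via Weinreb amide 19 (not isolated)
Conditions: MeNH(OMe)·HCl, iPrMgCl (excess), THF, −20 °C; then CH2=CHMgBr, −20 to 0 °C; inverse quench into cold aq. NaHSO4
Reagents that add atoms: none
Why: one-pot Weinreb ketone synthesis, in which the magnesium amide converts the ester into the Weinreb amide and its chelated tetrahedral adduct with the vinyl Grignard reagent collapses to the vinyl ketone only on the acidic quench, leaving the carbinol centre untouched.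

Step 9
Reactants: 14 (3S,4R,5S)-3-(chloromethyl)-3-hydroxy-5-[(Z)-2-iodoprop-1-en-1-yl]-4-vinyldihydrofuran-2(3H)-one; 20 (S)-4-hydroxy-4-methylhex-1-en-5-yn-3-one
Product: 21 (3S,4R,5R)-3-(chloromethyl)-3-hydroxy-5-[(1Z,5S)-5-hydroxy-2,5-dimethyl-6-oxoocta-1,7-dien-3-yn-1-yl]-4-vinyldihydrofuran-2(3H)-one
Conditions: PdCl2(PPh3)2 (5 mol%), CuI (10 mol%), Et3N, THF, rt
Reagents that add atoms: none
Why: Sonogashira coupling of the Z vinyl iodide with the terminal alkyne forms C3–C4 with retention of alkene geometry, the tertiary amine does not add to the vinyl ketone, and no stereocentre is involved.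

Step 10
Reactants: 21 (3S,4R,5R)-3-(chloromethyl)-3-hydroxy-5-[(1Z,5S)-5-hydroxy-2,5-dimethyl-6-oxoocta-1,7-dien-3-yn-1-yl]-4-vinyldihydrofuran-2(3H)-one
Product: 22 (3S,4R,5R)-3-(chloromethyl)-3-hydroxy-5-{(Z)-2-[(5S)-5-methyl-4-oxo-5-vinyl-4,5-dihydrofuran-2-yl]prop-1-en-1-yl}-4-vinyldihydrofuran-2(3H)-one
Conditions: AuCl3 (5 mol%), CH2Cl2, rt
Reagents that add atoms: none
Why: gold-catalysed heterocyclization/1,2-alkyl shift of a 2-hydroxy-2-alkynyl ketone, in which the ketone oxygen adds 5-endo-dig to the activated alkyne to give a 3-hydroxyfuranylium ion and the C1 methyl group then migrates suprafacially to C10 (α-ketol-type 1,2-shift) as C1 becomes the ketone, so the (S) carbinol configuration is transferred to the new quaternary centre C10 (S) and the 3(2H)-furanone is formed.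

Step 11
Reactants: 22 (3S,4R,5R)-3-(chloromethyl)-3-hydroxy-5-{(Z)-2-[(5S)-5-methyl-4-oxo-5-vinyl-4,5-dihydrofuran-2-yl]prop-1-en-1-yl}-4-vinyldihydrofuran-2(3H)-one
Product: 23 (6R,7R,10S,11S)-13-chloro-11-hydroxy-1-oxo-3,10-epoxygermacra-2,4Z,8Z-trien-6,12-olide (macrocyclic Z-C8=C9 alkene)
Conditions: second-generation Grubbs catalyst RuCl2(=CHPh)(H2IMes)(PCy3) (10 mol%), toluene (1 mM), 80 °C
Reagents that add atoms: none
Why: ring-closing metathesis of the two monosubstituted vinyl groups closes the ten-membered carbocycle with loss of ethene, the Z-C4=C5 alkene and the two rings holding the termini close, the ring size allowing only the Z-C8=C9 alkene and the electron-poor conjugated alkenes staying out.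

Step 12
Reactants: 23 (6R,7R,10S,11S)-13-chloro-11-hydroxy-1-oxo-3,10-epoxygermacra-2,4Z,8Z-trien-6,12-olide
Product: 24 (6R,7R,8S,9S,10S,11S)-13-chloro-8,9,11-trihydroxy-1-oxo-3,10-epoxygermacra-2,4Z-dien-6,12-olide
Conditions: OsO4 (5 mol%), NMO, acetone/H2O, 0 °C
Reagents that add atoms: osmium tetroxide, O=[Os](=O)(=O)=O; N-methylmorpholine N-oxide, C[N+]1([O-])CCOCC1; water, O
Why: Upjohn syn-dihydroxylation of the only unconjugated, electron-rich alkene, with osmylation from the outer face of the bridged macrocycle (anti to the C10 methyl group, on the side of the furanone oxygen bridge) converting the Z alkene into the 8S,9S cis-diol.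

Step 13
Reactants: 24 (6R,7R,8S,9S,10S,11S)-13-chloro-8,9,11-trihydroxy-1-oxo-3,10-epoxygermacra-2,4Z-dien-6,12-olide; 25 tigloyl chloride
Product: 26 CNP0272644.2 (the 8-O-tiglate of 24)
Conditions: pyridine, DMAP (10 mol%), CH2Cl2, −20 to 0 °C
Reagents that add atoms: none
Why: DMAP-catalysed acylation of the less hindered C8 hydroxyl, the C9 hydroxyl being neopentylic beside quaternary C10 and the C11 hydroxyl tertiary, with the E geometry of the acyl chloride kept under the weak base.

**Compound list**
1 | but-2-yn-1-ol | CC#CCO | starting material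
2 | sodium cyclic vinylalanate from 1 | CC1=CCO[Al-]1(OCCOC)OCCOC.[Na+] | intermediate
3 | (Z)-3-iodobut-2-en-1-ol | C/C(I)=C/CO | intermediate
4 | (Z)-3-iodobut-2-enal | C/C(I)=C/C=O | intermediate
5 | methyl propiolate | C#CC(=O)OC | starting material
6 | methyl (4R,5Z)-4-hydroxy-6-iodohept-5-en-2-ynoate | COC(=O)C#C[C@H](O)/C=C(/C)I | intermediate
7 | methyl (2Z,4S,5Z)-4-hydroxy-6-iodohepta-2,5-dienoate | COC(=O)/C=C\[C@H](O)/C=C(/C)I | intermediate
8 | (5S)-5-[(Z)-2-iodoprop-1-en-1-yl]furan-2(5H)-one | O=C1C=C[C@H](O1)/C=C(/C)I | intermediate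
9 | vinylmagnesium bromide | C=C[Mg]Br | starting material
10 | (4S,5S)-3-[(dimethylamino)methyl]-5-[(Z)-2-iodoprop-1-en-1-yl]-4-vinyldihydrofuran-2(3H)-one (C3 epimers) | C=C[C@@H]1[C@@H](/C=C(/C)I)OC(=O)C1CN(C)C | intermediate
11 | trimethylammonium iodide derived from 10 | C=C[C@@H]1[C@@H](/C=C(/C)I)OC(=O)C1C[N+](C)(C)C.[I-] | intermediate
12 | (4S,5S)-5-[(Z)-2-iodoprop-1-en-1-yl]-3-methylene-4-vinyldihydrofuran-2(3H)-one | C=C[C@@H]1[C@@H](/C=C(/C)I)OC(=O)C1=C | intermediate
13 | trichlorotitanium enolate of the 3-(chloromethyl) lactone | C=C[C@@H]1[C@@H](/C=C(/C)I)OC(O[Ti](Cl)(Cl)Cl)=C1CCl | intermediate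
14 | (3S,4R,5S)-3-(chloromethyl)-3-hydroxy-5-[(Z)-2-iodoprop-1-en-1-yl]-4-vinyldihydrofuran-2(3H)-one | C=C[C@@H]1[C@@H](/C=C(/C)I)OC(=O)[C@]1(O)CCl | intermediate
15 | ethyl pyruvate | CCOC(=O)C(C)=O | starting material
16 | ethynyltrimethylsilane | C#C[Si](C)(C)C | starting material
17 | ethyl (S)-2-hydroxy-2-methyl-4-(trimethylsilyl)but-3-ynoate | CCOC(=O)[C@@](C)(O)C#C[Si](C)(C)C | intermediate
18 | ethyl (S)-2-hydroxy-2-methylbut-3-ynoate | CCOC(=O)[C@@](C)(O)C#C | intermediate
19 | (S)-2-hydroxy-N-methoxy-N,2-dimethylbut-3-ynamide | CON(C)C(=O)[C@@](C)(O)C#C | intermediate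
20 | (S)-4-hydroxy-4-methylhex-1-en-5-yn-3-one | C=CC(=O)[C@@](C)(O)C#C | intermediate
21 | (3S,4R,5R)-3-(chloromethyl)-3-hydroxy-5-[(1Z,5S)-5-hydroxy-2,5-dimethyl-6-oxoocta-1,7-dien-3-yn-1-yl]-4-vinyldihydrofuran-2(3H)-one | C=C[C@@H]1[C@@H](/C=C(/C)C#C[C@](C)(O)C(=O)C=C)OC(=O)[C@]1(O)CCl | intermediate
22 | (3S,4R,5R)-3-(chloromethyl)-3-hydroxy-5-{(Z)-2-[(5S)-5-methyl-4-oxo-5-vinyl-4,5-dihydrofuran-2-yl]prop-1-en-1-yl}-4-vinyldihydrofuran-2(3H)-one | C=C[C@@H]1[C@@H](/C=C(/C)C2=CC(=O)[C@](C)(C=C)O2)OC(=O)[C@]1(O)CCl | intermediate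
23 | (6R,7R,10S,11S)-13-chloro-11-hydroxy-1-oxo-3,10-epoxygermacra-2,4Z,8Z-trien-6,12-olide | C[C@@]12OC(=CC1=O)/C(C)=C\[C@H]1OC(=O)[C@](O)(CCl)[C@@H]1/C=C\2 | intermediate
24 | (6R,7R,8S,9S,10S,11S)-13-chloro-8,9,11-trihydroxy-1-oxo-3,10-epoxygermacra-2,4Z-dien-6,12-olide | O[C@H]1[C@@H]2[C@@H](/C=C(/C)C3=CC(=O)[C@@](C)(O3)[C@H]1O)OC(=O)[C@]2(O)CCl | intermediate
25 | tigloyl chloride, (E)-2-methylbut-2-enoyl chloride | C/C=C(\C)C(Cl)=O | starting material
26 | CNP0272644.2, the 8-O-tiglate of 24 (6R,7S,8S,9S,10S,11S) | C/C=C(\C)C(=O)O[C@H]1[C@@H]2[C@@H](/C=C(/C)C3=CC(=O)[C@@](C)(O3)[C@H]1O)OC(=O)[C@]2(O)CCl | target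

**Summary**
Total steps: 13. Longest linear sequence: 11 (steps 1–6, then 9–13); steps 7–8 make the second fragment.

Three steps most likely to fail:

Step 6 (the proposed new chlorohydroxylation). The β-chloro titanium enolate may not form from an ester-type acceptor, or may revert to 12 before it is oxidized. The fallback uses known chemistry and sets out from 12. Nucleophilic (Weitz–Scheffer) epoxidation with tBuOOLi (tBuOOH, nBuLi, THF, −20 °C) puts the oxygen on C11 anti to the vinyl group and gives the spiro-epoxide (3R,6S,7R)-6-[(Z)-2-iodoprop-1-en-1-yl]-7-vinyl-1,5-dioxaspiro[2.4]heptan-4-one F1. HCl in dioxane at 0 °C then opens F1 at the CH2 terminus (the only carbon open to substitution) and the route is rejoined at 14.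

Step 11 (ring-closing metathesis). The ten-membered ring with seven sp2 carbons may be too strained, giving oligomers. The fallback sets out from 22 and replaces steps 11 and 12. Lemieux–Johnson cleavage of the two terminal vinyl groups (OsO4 cat., NaIO4, 2,6-lutidine, dioxane/H2O) gives the dialdehyde (2R,3R,4S)-4-(chloromethyl)-2-{(Z)-2-[(5S)-5-formyl-5-methyl-4-oxo-4,5-dihydrofuran-2-yl]prop-1-en-1-yl}-4-hydroxy-5-oxotetrahydrofuran-3-carbaldehyde F2. An intramolecular pinacol coupling with SmI2 (THF, −78 °C) then forms the C8–C9 bond and the cis-diol in one operation, and the route is rejoined at 24.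

Step 12 (face selectivity of the dihydroxylation). Neither my face argument nor the alternative has been modelled; if OsO4 attacks the other face, the 8,9-bis-epimer results. The fallback sets out from 23 and uses the Woodward cis-hydroxylation (I2, AgOAc, AcOH/H2O). The iodonium ion forms on the face OsO4 prefers, acetate opens it from the other side, and the acetoxonium ion that follows is hydrolysed to the cis-hydroxy acetate F3 (8-O-acetyl derivative of 24, possibly with its 9-O-acetyl isomer) on the opposite face. Methanolysis (HCl, MeOH, 0 °C) removes the acetate and the route is rejoined at 24.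

Further compounds
F1 | step 6 | (3R,6S,7R)-6-[(Z)-2-iodoprop-1-en-1-yl]-7-vinyl-1,5-dioxaspiro[2.4]heptan-4-one | C=C[C@@H]1[C@@H](/C=C(/C)I)OC(=O)[C@]12CO2
F2 | step 11 | (2R,3R,4S)-4-(chloromethyl)-2-{(Z)-2-[(5S)-5-formyl-5-methyl-4-oxo-4,5-dihydrofuran-2-yl]prop-1-en-1-yl}-4-hydroxy-5-oxotetrahydrofuran-3-carbaldehyde | O=C[C@@H]1[C@@H](/C=C(/C)C2=CC(=O)[C@](C)(C=O)O2)OC(=O)[C@]1(O)CCl
F3 | step 12 | 8-O-acetyl derivative of 24 (cis-hydroxy acetate) | CC(=O)O[C@H]1[C@@H]2[C@@H](/C=C(/C)C3=CC(=O)[C@@](C)(O3)[C@H]1O)OC(=O)[C@]2(O)CCl
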